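All runs were generated by integration with made-up constants, noise included.

Look into the closed vessel of this flask: L is held above the liquid, E starts from none, and G and Z wait for E. One concentration sets the order of the rate. While [E] holds steady, the step G + E + Z behaves as pseudo-first-order in [G] at a given charge of Z, so define the catalyst constant as ln([G] charged / [G] left) divided by time and by the [Z] charged.

| flask | G | L | Z | remark | time |
|---|---|---|---|---|---|
| elm | 0.12 M | 4 mM (held) | 0.42 mol% | run made earlier |  |
| oak | 0.12 M | 4 mM (held) | 0.66 mol% | run made earlier |  |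
| alder | 0.18 M | 4 mM (held) | 0.3 mol% | run made earlier |  |
| flask | 0.12 M | 4.0 mM (held) | 0.3 mol% |  | 10 min |

| run | time / min | X / % | G / % |
|---|---|---|---|
| elm | 0.833 | 1.7 | 99.5 |
| elm | 2.00 | 2.5 | 96.2 |
| elm | 4.00 | 6.4 | 94.1 |
| elm | 10.0 | 15.8 | 85.0 |
| oak | 2.50 | 6.0 | 93.7 |
| oak | 5.00 | 11.6 | 87.1 |
| oak | 8.00 | 19.2 | 80.6 |
| oak | 10.0 | 22.1 | 77.0 |
| alder | 1.33 | 3.6 | 98.1 |
| alder | 4.00 | 6.3 | 93.4 |
| alder | 6.00 | 10.9 | 90.3 |
| alder | 10.0 | 16.0 | 84.3 |

(scatter of a reading: 0.5 percentage points)
- at the start none of E is dissolved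
- steps under discussion: L <-> E; G + E + Z -> Z + X; E -> J; E + Z <-> Q
- X at 10 min, in percent of the G charged
- concentration of E in solution at 10 min, in percent of saturation

Take X at the last reading of each run as the G lost:

elm: 34.1 M⁻¹ min⁻¹
oak: 31.5 M⁻¹ min⁻¹
alder: 32.3 M⁻¹ min⁻¹
mean: 32.6 M⁻¹ min⁻¹

Now run this flask slowly, by my own reckoning, with [Z] charged at 0.360 mM. In the first instants L must fill the liquid with E, yet look at elm, where X reads 1.7% at 0.833 min and the steady rate asks 1.42%, with a scatter of 0.5 percentage points: no lag shows. In the middle, at 5.00 min, expect 5.70% of X, while the step draws 1.41 mM min⁻¹ of E from a liquid holding at most 4.0 mM, and that draw is what L must keep replacing. At the end, expect: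

X at 10 min = 11.1%

Put [E] close to saturation, though the readings give it no figure of mine. The forecast says 11.6% of X and 85% of saturation for [E], and of a slight fall in its constants it says that this “suggests E is drawn a little below saturation”.

The flask gives 11.3% of X, and [E] at 97.5% of saturation.

    L ⇌ E, rate k1*(csat - [E]) (kL = 16.0 min⁻¹)
    G + E + Z → Z + X (k = 13000 M⁻² min⁻¹)
    E → J (k = 0.0820 min⁻¹)
    E + Z ⇌ Q, settled at all times (K = 130 M⁻¹)

Read back from this flask, the constant is 33.3 M⁻¹ min⁻¹. At 10.0 min the flask holds 66.4% of its catalyst as Z and 33.6% as Q, a share hidden inside the constant: X stands at 11.3% rather than 16.4% because E + Z joins to Q over a run of this length, and X reaches 70.4% by 100 min. Charged with 0.30 M of G at the same loading, the constant gives 25.5%, and the neighbour flask so charged gave 24.5%.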